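## Retrosynthetic overview

1. The last bond made is the exocyclic N2–C amidine. Naamidine B comes from the free 4,5-dibenzyl-2-aminoimidazole (naamine level) and 1-methylparabanic acid, the order proposed for naamine → naamidine in nature.
2. The C5–CH2Ar bond joins a 4-monobenzyl-1-methyl-2-aminoimidazole (C6–C3–guanidine unit) to isovanillin (C6–C1 unit). The finished ring acts as the C-nucleophile, so no fully substituted α-aminoketone and no imidazole metalation is needed.
3. Ring A (the 2-aminoimidazole) is closed by amidino transfer from cyanamide to an α-(methylamino)ketone, followed by cyclodehydration of the α-guanidino ketone. The sarcosine nitrogen fixes the N-methyl site.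
4. The α-aminoketone comes from Boc-sarcosine methyl ester and 4-methoxyphenylacetic acid by decarboxylative Claisen acylation, the laboratory copy of an α-oxoamine-synthase step.
5. Ring order: ring A first (step 2). Ring B (the imidazolidinetrione) is made separately from N-methylurea and oxalyl chloride (step 4) and joined last (step 5).

Assumption: the SMILES holds no stereocentre and no stereogenic double bond, so naamidine B is achiral and there is no enantiomer to select; the amidine is drawn as the given NH tautomer.

## Route

Step 1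
Reactants: 1 methyl N-(tert-butoxycarbonyl)-N-methylglycinate (Boc-Sar-OMe); 2 (4-methoxyphenyl)acetic acid
Product: 5 tert-butyl N-[3-(4-methoxyphenyl)-2-oxopropyl]-N-methylcarbamate, via magnesium enediolate 3 (not isolated), via beta-keto acid 4 (not isolated)
Conditions: 2 (2.2 equiv), iPrMgCl (4.4 equiv), THF, 0 → 45 °C, 2 h; 1 (1.0 equiv), 0 °C → rt; 1 M aq. HCl to pH 3, 40 °C, 30 min
Reagents that add atoms: isopropylmagnesium chloride, CC(C)[Mg]Cl (gives the MgCl groups of 3 only; none stays in 5)
Why: Ivanov-type decarboxylative Claisen condensation, a reaction type known for arylacetic and chloroacetic acid dianions with N-Boc amino esters, in which the C-nucleophilic enediolate 3 acylates at the ester of 1 (the Boc carbonyl is far less electrophilic and there is no N–H to quench base), the product stays masked as its enolate until the quench, and the α-aryl β-keto acid 4 loses CO2 on mild warming together with its racemic centre.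

Step 2
Reactants: 5 tert-butyl N-[3-(4-methoxyphenyl)-2-oxopropyl]-N-methylcarbamate; 6 cyanamide
Product: 9 4-(4-methoxybenzyl)-1-methyl-1H-imidazol-2-amine, via aminoketone 7 (not isolated), via guanidino ketone 8 (not isolated)
Conditions: 4 M HCl/dioxane, rt, 1 h, evaporate; 6 (50 wt % aq., 5 equiv), H2O–EtOH 1:1, pH 4.5, 95 °C, 3 h; aq. Na2CO3 work-up
Reagents that add atoms: none
Why: Marckwald-type cyanamide condensation, copying the amidino transfer and cyclisation proposed for the C6–C3 unit in the biogenesis, in which amine 7 is mostly protonated at pH 4.5 (suppressing dihydropyrazine self-condensation) yet still adds to cyanamide, and the α-guanidino ketone 8 cyclodehydrates to the aromatic ring with the methyl-bearing nitrogen necessarily ending as N1 next to the unsubstituted C5; no stereocentre is formed.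

Step 3
Reactants: 9 4-(4-methoxybenzyl)-1-methyl-1H-imidazol-2-amine; 10 isovanillin (3-hydroxy-4-methoxybenzaldehyde)
Product: 14 5-(3-hydroxy-4-methoxybenzyl)-4-(4-methoxybenzyl)-1-methyl-1H-imidazol-2-amine, via iminium phenolate 11 (not isolated), via Mannich base 12 (not isolated), via azafulvene 13 (not isolated)
Conditions: 10 (1.2 equiv), pyrrolidine (1.5 equiv), 4 Å MS, EtOH, 70 °C, 16 h, Ar; then AcOH (5 equiv), Hantzsch ester (diethyl 2,6-dimethyl-1,4-dihydropyridine-3,5-dicarboxylate, 1.5 equiv), 70 °C, 4 h
Reagents that add atoms: pyrrolidine, C1CCNC1 (held in 11 and 12 only; released again before 13)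
Why: Proposed new method: C5 of a 2-aminoimidazole is the β-carbon of a cyclic guanidine-enamine, so it should attack iminium ion 11 in an aza-Friedel–Crafts (Mannich/Betti-type) reaction while N-attack gives only labile aminals that revert, after which acid expels pyrrolidine from 12 to give the vinylogous guanidinium form of 13, which takes hydride from the Hantzsch ester at the benzylic carbon and re-aromatises (this mirrors the C6–C1 benzylation of monobenzyl congeners assumed in the biogenesis); the closest known reaction types are hydroxyalkylation of 2-aminoimidazoles by aldehydes at C4/C5, three-component aza-Friedel–Crafts alkylation of imidazo[1,2-a]pyridines at C3, reductive deamination of gramine-type Mannich bases, and Hantzsch-ester reduction of alkylideneindoleninium ions; the racemic centre of 12 is erased and none remains.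

Step 4
Reactants: 15 N-methylurea; 16 oxalyl chloride
Product: 17 1-methylimidazolidine-2,4,5-trione (1-methylparabanic acid)
Conditions: 16 (1.1 equiv), THF, 0 → 65 °C, 2 h; evaporate, recrystallise (EtOAc)
Reagents that add atoms: none
Why: Double N-acylation of a urea by oxalyl chloride (the classical parabanic acid synthesis), driven by loss of HCl and closure of a five-membered ring; no stereocentre.

Step 5
Reactants: 14 5-(3-hydroxy-4-methoxybenzyl)-4-(4-methoxybenzyl)-1-methyl-1H-imidazol-2-amine; 17 1-methylimidazolidine-2,4,5-trione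
Product: 21 naamidine B, via N-silyl trione 18 (not isolated), via O-silyl amine 19 (not isolated), via O-silyl naamidine B 20 (not isolated)
Conditions: 17 (1.5 equiv), BSA (4 equiv), MeCN, 80 °C, 1 h; 14, PhMe, 110 °C, 16 h; 1 M aq. citric acid/THF work-up, rt
Reagents that add atoms: N,O-bis(trimethylsilyl)acetamide (BSA), CC(=N[Si](C)(C)C)O[Si](C)(C)C (gives the Me3Si groups of 18, 19 and 20 only; none stays in 21)
Why: Silyl-mediated addition–elimination (amidine-forming condensation), established for closely related 4,5-dibenzyl-2-aminoimidazoles carrying a free phenol, in which silylation removes the acidic N3–H that would otherwise only protonate the basic amine and turns the neighbouring C4 carbonyl into an O-silyl-imidate-type electrophile, so the 2-amino group attacks C4 rather than C5, silanol is lost and the product tautomerises to the conjugated NH-amidine, with the phenol silyl ether falling off on work-up; no stereocentre.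

## Compound list

1 | methyl N-(tert-butoxycarbonyl)-N-methylglycinate (Boc-Sar-OMe) | COC(=O)CN(C)C(=O)OC(C)(C)C | starting material
2 | (4-methoxyphenyl)acetic acid | COc1ccc(CC(=O)O)cc1 | starting material
3 | bis(chloromagnesium) enediolate of 2 (Ivanov reagent) | COc1ccc(C=C(O[Mg]Cl)O[Mg]Cl)cc1 | intermediate
4 | 4-[(tert-butoxycarbonyl)(methyl)amino]-2-(4-methoxyphenyl)-3-oxobutanoic acid (racemic, centre lost on decarboxylation) | CC(C)(C)OC(=O)N(C)CC(=O)C(C(=O)O)c1ccc(OC)cc1 | intermediate
5 | tert-butyl N-[3-(4-methoxyphenyl)-2-oxopropyl]-N-methylcarbamate | CC(C)(C)OC(=O)N(C)CC(=O)Cc1ccc(OC)cc1 | intermediate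
6 | cyanamide | NC#N | starting material
7 | 1-(4-methoxyphenyl)-3-(methylamino)propan-2-one (handled as its hydrochloride) | CNCC(=O)Cc1ccc(OC)cc1 | intermediate
8 | 1-[3-(4-methoxyphenyl)-2-oxopropyl]-1-methylguanidine | CN(CC(=O)Cc1ccc(OC)cc1)C(N)=N | intermediate
9 | 4-(4-methoxybenzyl)-1-methyl-1H-imidazol-2-amine | COc1ccc(Cc2cn(C)c(N)n2)cc1 | intermediate
10 | isovanillin (3-hydroxy-4-methoxybenzaldehyde) | COc1ccc(C=O)cc1O | starting material
11 | 1-(4-methoxy-3-oxidobenzylidene)pyrrolidin-1-ium (iminium phenolate zwitterion) | COc1ccc(C=[N+]2CCCC2)cc1[O-] | intermediate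
12 | 5-[(3-hydroxy-4-methoxyphenyl)(pyrrolidin-1-yl)methyl]-4-(4-methoxybenzyl)-1-methyl-1H-imidazol-2-amine (racemic, centre erased in the same step) | COc1ccc(Cc2nc(N)n(C)c2C(N2CCCC2)c2ccc(OC)c(O)c2)cc1 | intermediate
13 | 5-(3-hydroxy-4-methoxybenzylidene)-4-(4-methoxybenzyl)-1-methyl-1,5-dihydro-2H-imidazol-2-imine (E/Z mixture, geometry lost on reduction; reacts N-protonated) | COc1ccc(CC2=NC(=N)N(C)C2=Cc2ccc(OC)c(O)c2)cc1 | intermediate
14 | 5-(3-hydroxy-4-methoxybenzyl)-4-(4-methoxybenzyl)-1-methyl-1H-imidazol-2-amine | COc1ccc(Cc2nc(N)n(C)c2Cc2ccc(OC)c(O)c2)cc1 | intermediate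
15 | N-methylurea | CNC(N)=O | starting material
16 | oxalyl chloride | O=C(Cl)C(=O)Cl | starting material
17 | 1-methylimidazolidine-2,4,5-trione (1-methylparabanic acid) | CN1C(=O)NC(=O)C1=O | intermediate
18 | 1-methyl-3-(trimethylsilyl)imidazolidine-2,4,5-trione (in equilibrium with its O-silyl imidate) | CN1C(=O)C(=O)N([Si](C)(C)C)C1=O | intermediate
19 | 4-(4-methoxybenzyl)-5-[4-methoxy-3-(trimethylsilyloxy)benzyl]-1-methyl-1H-imidazol-2-amine | COc1ccc(Cc2nc(N)n(C)c2Cc2ccc(OC)c(O[Si](C)(C)C)c2)cc1 | intermediate
20 | O-trimethylsilyl naamidine B | COc1ccc(Cc2nc(NC3=NC(=O)N(C)C3=O)n(C)c2Cc2ccc(OC)c(O[Si](C)(C)C)c2)cc1 | intermediate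
21 | naamidine B (achiral) | COc1ccc(Cc2nc(NC3=NC(=O)N(C)C3=O)n(C)c2Cc2ccc(OC)c(O)c2)cc1 | target

## Step count and risks

- **Total step count:** 5.
- **Longest linear sequence:** 4 (steps 1, 2, 3, 5). Step 4 is a one-step side branch.

**Most likely to fail, first: step 3.** The reaction has no precedent on a free 2-aminoimidazole. The electron-rich aldehyde may react slowly at the crowded C5, and N2-benzylation or reduction of 11 to the benzylpyrrolidine may compete. The fallback reverses the polarity at C5. Setting out from 9, the amino group is masked with DMF dimethyl acetal (PhMe, 90 °C) as N'-[4-(4-methoxybenzyl)-1-methylimidazol-2-yl]-N,N-dimethylformamidine F1. NIS (MeCN, 0 °C) converts this into the 5-iodoimidazole F2. Iodine–magnesium exchange (iPrMgCl·LiCl, THF, −20 °C) gives the imidazol-5-ylmagnesium chloride F3, which is added to the sodium phenolate of isovanillin F4 (made from 10 with NaH in THF) to give the secondary carbinol F5. Ionic deoxygenation (Et3SiH, TFA/CH2Cl2, rt) gives the 5-benzyl formamidine F6. Hydrolysis (2 M aq. HCl/EtOH, 80 °C) then removes the amidine and comes back to the route at 14.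

**Second: step 1.** The basic dianion may enolise ester 1 instead of acylating, and the electron-rich acid may metalate incompletely. The fallback replaces the decarboxylative Claisen with a ketone synthesis from a benzylic Grignard reagent. Setting out from 1, MeNHOMe·HCl/iPrMgCl (THF, −10 °C) gives the Weinreb amide F7. Commercial 4-methoxybenzylmagnesium chloride (THF, 0 °C) adds once to its chelated carbonyl and comes back to the route at 5.

**Third: step 2.** Aminoketone 7 may self-condense to a dihydropyrazine, and cyanamide may oligomerise in hot water. The fallback builds the guanidine with a protected amidine-transfer reagent in aprotic medium instead of free cyanamide in water. Setting out from 5, HCl/dioxane gives 7 as its isolated hydrochloride. N,N'-di-Boc-N''-triflylguanidine (Et3N, CH2Cl2, rt) converts it into the di-Boc guanidino ketone F8. TFA/CH2Cl2 strips both Boc groups, so 8 forms under acid and cyclodehydrates, coming back to the route at 9.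

## Further compounds

F1 | step 3 | N'-[4-(4-methoxybenzyl)-1-methyl-1H-imidazol-2-yl]-N,N-dimethylformamidine | CN(C)/C=N/c1nc(Cc2ccc(OC)cc2)cn1C
F2 | step 3 | N'-[5-iodo-4-(4-methoxybenzyl)-1-methyl-1H-imidazol-2-yl]-N,N-dimethylformamidine | CN(C)/C=N/c1nc(Cc2ccc(OC)cc2)c(I)n1C
F3 | step 3 | {2-[(dimethylaminomethylidene)amino]-4-(4-methoxybenzyl)-1-methyl-1H-imidazol-5-yl}magnesium chloride | CN(C)/C=N/c1nc(Cc2ccc(OC)cc2)c([Mg]Cl)n1C
F4 | step 3 | sodium 5-formyl-2-methoxyphenolate | COc1ccc(C=O)cc1[O-].[Na+]
F5 | step 3 | N'-{5-[hydroxy(3-hydroxy-4-methoxyphenyl)methyl]-4-(4-methoxybenzyl)-1-methyl-1H-imidazol-2-yl}-N,N-dimethylformamidine (racemic) | CN(C)/C=N/c1nc(Cc2ccc(OC)cc2)c(C(O)c2ccc(OC)c(O)c2)n1C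
F6 | step 3 | N'-[5-(3-hydroxy-4-methoxybenzyl)-4-(4-methoxybenzyl)-1-methyl-1H-imidazol-2-yl]-N,N-dimethylformamidine | CN(C)/C=N/c1nc(Cc2ccc(OC)cc2)c(Cc2ccc(OC)c(O)c2)n1C
F7 | step 1 | tert-butyl N-{2-[methoxy(methyl)amino]-2-oxoethyl}-N-methylcarbamate | CON(C)C(=O)CN(C)C(=O)OC(C)(C)C
F8 | step 2 | N,N'-bis(tert-butoxycarbonyl)-N''-[3-(4-methoxyphenyl)-2-oxopropyl]-N''-methylguanidine | CC(C)(C)OC(=O)NC(=NC(=O)OC(C)(C)C)N(C)CC(=O)Cc1ccc(OC)cc1
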